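Added ligand cannot take up more enzyme than its own charge, one enzyme per idle complex, so c_enzyme in this flask must lie between two limits.

| flask | substrate | enzyme | added ligand | remark |
|---|---|---|---|---|
| theta | 0.065 M | 1.3 µM | 0.99 µM | run made earlier |
| epsilon | 0.098 M | 1.3 µM | 0.99 µM | run made earlier |
| flask | 0.13 M | 1.3 µM | 0.99 µM |  |

- theta (time / s: product / %, substrate / %): 10.0: 35.4, 64.5; 15.0: 45.3, 54.7; 25.0: 61.0, 39.0; 40.0: 74.5, 25.1; 60.0: 85.2, 16.3; 120: 96.1, 7.3
- epsilon (time / s: product / %, substrate / %): 10.0: 32.9, 67.8; 15.0: 42.5, 56.7; 25.0: 56.8, 44.2; 40.0: 71.0, 28.8; 60.0: 79.2, 19.0; 120: 92.5, 7.5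

(each reading ± 1 percentage point)

- on the list of suspects stand: enzyme + added ligand <-> idle complex; substrate + enzyme -> product + enzyme
- no earlier run changes the charge of enzyme; that part of a forecast is a guess

1. factor on the rate of making product when 30% of the substrate are converted if enzyme is charged twice over
2. factor on the rate when 30% of the substrate are converted if enzyme is charged at 0.12 µM instead

The lower limit rests on the enzyme excess, the charge of enzyme minus the charge of added ligand 0.310 µM. With the rate taken as proportional to c_enzyme at a given conversion, the limits give:

ligand unbound: c_enzyme = charge; doubling gives 2; 0.12 µM gives 0.0923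

ligand fully bound: c_enzyme = excess; doubling gives 5.19; 0.12 µM gives an excess of −0.870 µM, so ligand outnumbers enzyme and the factor tends towards nil

The theta run can be read as the passage between them. Its pseudo-first-order constant for substrate reads 0.0439 s⁻¹ over the first 10.0 s and 0.0134 s⁻¹ over the last interval. That is a drop of 3.28 as read, against 4.19 for charge over excess.

Product in that run already stands at 35.4% after 10.0 s, past the 30% asked about. My own reckoning therefore puts the doubled flask near the unbound limit. The flask with 0.12 µM needs roughly 108 s or longer to reach that conversion, so it belongs near the bound limit.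

The forecast gives 2.7 and 0.02, holding that “The simple suspect list fits if the ligand binds slowly”.

The simulation gives 2.22 and 0.00239.

    enzyme + added ligand ⇌ idle complex (K = 5.28 × 10⁷ L mol⁻¹, k = 23400 L mol⁻¹ s⁻¹)
    substrate + enzyme → product + enzyme, rate k2*[substrate]*[enzyme]/(1 + ([substrate]/Km2) + ([product]/Kp2)) (0.227 M, 0.135 M, k = 50200 L mol⁻¹ s⁻¹)

The run with the binding step taken away, both ways, has an apparent order in enzyme of 1.0 at 30% conversion, against 1.2 with it, so that step is part of the reason for the higher order. At 30.0 min this flask holds 27.7% of its catalyst as enzyme, a little above the 23.8% that the excess gives. In the flask with 0.12 µM, ligand exceeds enzyme by 0.870 µM, and with the binding constant 5.28 × 10⁷ L mol⁻¹ that excess reckons to an enzyme share of 2.13%, where the simulated share at 30% conversion is 2.12%.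

The readings were computed for substances that don't exist, noise included.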